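## Retrosynthetic overview

1. Both stereocentres are bought: C2 in (2S)-naringenin (1), and the oxirane carbon in methyl (4S)-2,2-dimethyl-1,3-dioxolane-4-carboxylate (2), carried as a carbinol and inverted once on ring closure.
2. Oxirane ⇒ β-hydroxy mesylate (internal SN2) with the 4'-oxygen silylated; it is closed only after every C–C bond is in place.
3. C6-prenyl ⇒ C6-allyl (cross-metathesis) ⇒ 5-O-allyl ether; the C6–C bond is made by an Eu(fod)3-catalysed [3,3] Claisen rearrangement (key step).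
4. C3'–CH2 bond ⇒ 3'-iodo-7-O-pivaloylnaringenin plus a C5 iodo-diol made from 2, joined by nickel-catalysed reductive coupling.
5. Ring order: rings A, B and C come intact with 1; the oxirane is the only ring formed (step 12).

Assumption: 1 is bought as the single (2S) enantiomer and 2 as the L-serine-derived (S) ester; basic steps are kept cold and short so that C2 is not epimerised.

## Route

Step 1
Reactants: 1 (2S)-naringenin
Product: 3 (2S)-5-hydroxy-2-(4-hydroxyphenyl)-4-oxochroman-7-yl pivalate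
Conditions: PivCl (1.05 equiv), iPr2NEt, THF, −20 °C
Reagents that add atoms: pivaloyl chloride, CC(C)(C)C(Cl)=O
Why: Chemoselective O-acylation of the most acidic phenol (7-OH, para to the carbonyl) leaves the chelated 5-OH and the 4'-OH free and makes ring A electron-poorer; C2 is not touched.

Step 2
Reactants: 3 (2S)-5-hydroxy-2-(4-hydroxyphenyl)-4-oxochroman-7-yl pivalate
Product: 4 (2S)-5-hydroxy-2-(4-hydroxy-3-iodophenyl)-4-oxochroman-7-yl pivalate
Conditions: I2 (1.0 equiv), NaHCO3, THF/H2O, 0 °C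
Reagents that add atoms: iodine, I-I
Why: Electrophilic aromatic iodination through the only phenolate that bicarbonate can form (4'-O; the 5-OH is locked in its hydrogen bond to C4=O and ring A carries an ester), so iodine enters ortho to the 4'-oxygen at C3'.

Step 3
Reactants: 2 methyl (4S)-2,2-dimethyl-1,3-dioxolane-4-carboxylate
Product: 5 2-[(4S)-2,2-dimethyl-1,3-dioxolan-4-yl]propan-2-ol
Conditions: MeMgBr (2.5 equiv), THF, 0 °C to rt; H2O quench
Reagents that add atoms: methylmagnesium bromide, C[Mg]Br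
Why: Double Grignard addition to the ester gives the tertiary alcohol without touching the bought stereocentre.

Step 4
Reactants: 5 2-[(4S)-2,2-dimethyl-1,3-dioxolan-4-yl]propan-2-ol
Product: 6 (2S)-3-methylbutane-1,2,3-triol
Conditions: AcOH/H2O (4:1), 40 °C; evaporate
Reagents that add atoms: none
Why: Acid-catalysed acetal hydrolysis frees the primary and secondary hydroxyls with the configuration unchanged.

Step 5
Reactants: 6 (2S)-3-methylbutane-1,2,3-triol
Product: 7 (2R)-1-iodo-3-methylbutane-2,3-diol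
Conditions: PPh3 (1.1 equiv), I2 (1.1 equiv), imidazole, THF/MeCN, 0 °C
Reagents that add atoms: iodine, I-I
Why: Appel iodination is selective for the primary hydroxyl (SN2 at CH2), so the carbinol centre keeps its geometry; the descriptor changes to R only because CH2I now outranks the carbinol carbon.

Step 6
Reactants: 4 (2S)-5-hydroxy-2-(4-hydroxy-3-iodophenyl)-4-oxochroman-7-yl pivalate; 7 (2R)-1-iodo-3-methylbutane-2,3-diol
Product: 8 (2S)-2-{3-[(2S)-2,3-dihydroxy-3-methylbutyl]-4-hydroxyphenyl}-5-hydroxy-4-oxochroman-7-yl pivalate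
Conditions: NiI2·xH2O (10 mol %), 4,4'-dimethoxy-2,2'-bipyridine (10 mol %), NaI (25 mol %), pyridine (10 mol %), Zn dust (2 equiv), DMPU, 60 °C
Reagents that add atoms: none
Why: Nickel-catalysed reductive cross-electrophile coupling joins the aryl iodide to the primary alkyl radical from 7 while tolerating ketone, ester and free OH groups; the radical sits one carbon away from the carbinol stereocentre, which is carried over unchanged from 2 (now S by the priority rules).

Step 7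
Reactants: 8 (2S)-2-{3-[(2S)-2,3-dihydroxy-3-methylbutyl]-4-hydroxyphenyl}-5-hydroxy-4-oxochroman-7-yl pivalate
Product: 9 (2S)-2-{3-[(2S)-2,3-dihydroxy-3-methylbutyl]-4-(triisopropylsilyloxy)phenyl}-5-hydroxy-4-oxochroman-7-yl pivalate
Conditions: TIPSCl (1.1 equiv), imidazole, DMF, 0 °C to rt
Reagents that add atoms: triisopropylsilyl chloride, CC(C)[Si](Cl)(C(C)C)C(C)C
Why: The bulky silyl chloride silylates the free, unchelated 4'-phenol but not the hindered secondary and tertiary alcohols or the chelated 5-OH.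

Step 8
Reactants: 9 (2S)-2-{3-[(2S)-2,3-dihydroxy-3-methylbutyl]-4-(triisopropylsilyloxy)phenyl}-5-hydroxy-4-oxochroman-7-yl pivalate
Product: 10 (2S)-5-hydroxy-2-{3-[(2S)-3-hydroxy-3-methyl-2-(methylsulfonyloxy)butyl]-4-(triisopropylsilyloxy)phenyl}-4-oxochroman-7-yl pivalate
Conditions: MsCl (1.2 equiv), Et3N, CH2Cl2, −20 °C
Reagents that add atoms: methanesulfonyl chloride, CS(Cl)(=O)=O
Why: Sulfonylation of the only secondary alcohol (tertiary OH and chelated phenol are inert at low temperature) turns the carbinol oxygen into a leaving group with retention.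

Step 9
Reactants: 10 (2S)-5-hydroxy-2-{3-[(2S)-3-hydroxy-3-methyl-2-(methylsulfonyloxy)butyl]-4-(triisopropylsilyloxy)phenyl}-4-oxochroman-7-yl pivalate
Product: 11 (2S)-5-(allyloxy)-2-{3-[(2S)-3-hydroxy-3-methyl-2-(methylsulfonyloxy)butyl]-4-(triisopropylsilyloxy)phenyl}-4-oxochroman-7-yl pivalate
Conditions: allyl alcohol (1.5 equiv), PPh3, DIAD, THF, 0 °C to rt
Reagents that add atoms: allyl alcohol, C=CCO
Why: Mitsunobu etherification of the last free acidic OH (5-OH) with a primary alcohol; the tertiary alcohol cannot be activated and no stereocentre is involved.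

Step 10
Reactants: 11 (2S)-5-(allyloxy)-2-{3-[(2S)-3-hydroxy-3-methyl-2-(methylsulfonyloxy)butyl]-4-(triisopropylsilyloxy)phenyl}-4-oxochroman-7-yl pivalate
Product: 13 (2S)-6-allyl-5-hydroxy-2-{3-[(2S)-3-hydroxy-3-methyl-2-(methylsulfonyloxy)butyl]-4-(triisopropylsilyloxy)phenyl}-4-oxochroman-7-yl pivalate, via ortho-dienone 12 (not isolated)
Conditions: Eu(fod)3 (10 mol %), PhCl, 80 °C
Reagents that add atoms: none
Why: Eu(fod)3 chelates the C4 carbonyl and the 5-O-allyl oxygen and accelerates the aromatic [3,3] Claisen rearrangement, which can deliver the allyl group only to C6 (the other ortho carbon is C4a) before enolisation restores the chelated 5-OH; both stereocentres are spectators.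

Step 11
Reactants: 13 (2S)-6-allyl-5-hydroxy-2-{3-[(2S)-3-hydroxy-3-methyl-2-(methylsulfonyloxy)butyl]-4-(triisopropylsilyloxy)phenyl}-4-oxochroman-7-yl pivalate
Product: 14 (2S)-5-hydroxy-2-{3-[(2S)-3-hydroxy-3-methyl-2-(methylsulfonyloxy)butyl]-4-(triisopropylsilyloxy)phenyl}-6-(3-methylbut-2-enyl)-4-oxochroman-7-yl pivalate
Conditions: 2-methylbut-2-ene (excess), second-generation Grubbs catalyst (5 mol %), CH2Cl2, 40 °C
Reagents that add atoms: 2-methylbut-2-ene, CC=C(C)C
Why: Olefin cross-metathesis of the terminal allyl group with excess 2-methylbut-2-ene gives the trisubstituted prenyl alkene with loss of propene.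

Step 12
Reactants: 14 (2S)-5-hydroxy-2-{3-[(2S)-3-hydroxy-3-methyl-2-(methylsulfonyloxy)butyl]-4-(triisopropylsilyloxy)phenyl}-6-(3-methylbut-2-enyl)-4-oxochroman-7-yl pivalate
Product: 16 (2S)-2-{3-[((2R)-3,3-dimethyloxiran-2-yl)methyl]-4-(triisopropylsilyloxy)phenyl}-5,7-dihydroxy-6-(3-methylbut-2-enyl)chroman-4-one, via pivaloyl epoxide 15 (not isolated)
Conditions: K2CO3 (3 equiv), MeOH, 0 °C to rt
Reagents that add atoms: none
Why: Internal Williamson SN2 by the tertiary alkoxide displaces the neighbouring mesylate with inversion, turning the (S)-carbinol carbon into the (R)-oxirane carbon, while the activated 7-pivalate is removed by transesterification and the base-stable silyl ether keeps the 4'-oxygen from competing.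

Step 13
Reactants: 16 (2S)-2-{3-[((2R)-3,3-dimethyloxiran-2-yl)methyl]-4-(triisopropylsilyloxy)phenyl}-5,7-dihydroxy-6-(3-methylbut-2-enyl)chroman-4-one
Product: 17 (2S)-2-{3-[((2R)-3,3-dimethyloxiran-2-yl)methyl]-4-hydroxyphenyl}-5,7-dihydroxy-6-(3-methylbut-2-enyl)chroman-4-one
Conditions: TBAF (1.2 equiv), AcOH (1.2 equiv), THF, 0 °C, 15 min; pH 7 buffer work-up
Reagents that add atoms: none
Why: Buffered fluoride desilylation releases the phenol as neutral ArOH, so the adjacent oxirane is opened neither by phenolate nor by acid, and no stereocentre is touched.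

## Compound list

1 | (2S)-naringenin, (2S)-5,7-dihydroxy-2-(4-hydroxyphenyl)chroman-4-one | Oc1cc2c(c(O)c1)C(=O)C[C@@H](c1ccc(O)cc1)O2 | starting material
2 | methyl (4S)-2,2-dimethyl-1,3-dioxolane-4-carboxylate | COC(=O)[C@@H]1COC(C)(C)O1 | starting material
3 | (2S)-5-hydroxy-2-(4-hydroxyphenyl)-4-oxochroman-7-yl pivalate | CC(C)(C)C(=O)Oc1cc2c(c(O)c1)C(=O)C[C@@H](c1ccc(O)cc1)O2 | intermediate
4 | (2S)-5-hydroxy-2-(4-hydroxy-3-iodophenyl)-4-oxochroman-7-yl pivalate | CC(C)(C)C(=O)Oc1cc2c(c(O)c1)C(=O)C[C@@H](c1ccc(O)c(I)c1)O2 | intermediate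
5 | 2-[(4S)-2,2-dimethyl-1,3-dioxolan-4-yl]propan-2-ol | CC(C)(O)[C@@H]1COC(C)(C)O1 | intermediate
6 | (2S)-3-methylbutane-1,2,3-triol | CC(C)(O)[C@@H](O)CO | intermediate
7 | (2R)-1-iodo-3-methylbutane-2,3-diol | CC(C)(O)[C@@H](O)CI | intermediate
8 | (2S)-2-{3-[(2S)-2,3-dihydroxy-3-methylbutyl]-4-hydroxyphenyl}-5-hydroxy-4-oxochroman-7-yl pivalate | CC(C)(C)C(=O)Oc1cc2c(c(O)c1)C(=O)C[C@@H](c1ccc(O)c(C[C@H](O)C(C)(C)O)c1)O2 | intermediate
9 | (2S)-2-{3-[(2S)-2,3-dihydroxy-3-methylbutyl]-4-(triisopropylsilyloxy)phenyl}-5-hydroxy-4-oxochroman-7-yl pivalate | CC(C)(C)C(=O)Oc1cc2c(c(O)c1)C(=O)C[C@@H](c1ccc(O[Si](C(C)C)(C(C)C)C(C)C)c(C[C@H](O)C(C)(C)O)c1)O2 | intermediate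
10 | (2S)-5-hydroxy-2-{3-[(2S)-3-hydroxy-3-methyl-2-(methylsulfonyloxy)butyl]-4-(triisopropylsilyloxy)phenyl}-4-oxochroman-7-yl pivalate | CC(C)(C)C(=O)Oc1cc2c(c(O)c1)C(=O)C[C@@H](c1ccc(O[Si](C(C)C)(C(C)C)C(C)C)c(C[C@H](OS(C)(=O)=O)C(C)(C)O)c1)O2 | intermediate
11 | (2S)-5-(allyloxy)-2-{3-[(2S)-3-hydroxy-3-methyl-2-(methylsulfonyloxy)butyl]-4-(triisopropylsilyloxy)phenyl}-4-oxochroman-7-yl pivalate | CC(C)(C)C(=O)Oc1cc2c(c(OCC=C)c1)C(=O)C[C@@H](c1ccc(O[Si](C(C)C)(C(C)C)C(C)C)c(C[C@H](OS(C)(=O)=O)C(C)(C)O)c1)O2 | intermediate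
12 | ortho-dienone of the Claisen step: 6-allyl-5-oxo-5,6-dihydro tautomer of 13, C6 configuration undefined (formed in the flask, not isolated) | C=CCC1C(OC(=O)C(C)(C)C)=CC2=C(C1=O)C(=O)C[C@@H](c1ccc(O[Si](C(C)C)(C(C)C)C(C)C)c(C[C@H](OS(C)(=O)=O)C(C)(C)O)c1)O2 | intermediate
13 | (2S)-6-allyl-5-hydroxy-2-{3-[(2S)-3-hydroxy-3-methyl-2-(methylsulfonyloxy)butyl]-4-(triisopropylsilyloxy)phenyl}-4-oxochroman-7-yl pivalate | C=CCc1c(OC(=O)C(C)(C)C)cc2c(c1O)C(=O)C[C@@H](c1ccc(O[Si](C(C)C)(C(C)C)C(C)C)c(C[C@H](OS(C)(=O)=O)C(C)(C)O)c1)O2 | intermediate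
14 | (2S)-5-hydroxy-2-{3-[(2S)-3-hydroxy-3-methyl-2-(methylsulfonyloxy)butyl]-4-(triisopropylsilyloxy)phenyl}-6-(3-methylbut-2-enyl)-4-oxochroman-7-yl pivalate | CC(C)=CCc1c(OC(=O)C(C)(C)C)cc2c(c1O)C(=O)C[C@@H](c1ccc(O[Si](C(C)C)(C(C)C)C(C)C)c(C[C@H](OS(C)(=O)=O)C(C)(C)O)c1)O2 | intermediate
15 | pivaloyl epoxide: (2S)-2-{3-[((2R)-3,3-dimethyloxiran-2-yl)methyl]-4-(triisopropylsilyloxy)phenyl}-5-hydroxy-6-(3-methylbut-2-enyl)-4-oxochroman-7-yl pivalate (formed in the flask, not isolated) | CC(C)=CCc1c(OC(=O)C(C)(C)C)cc2c(c1O)C(=O)C[C@@H](c1ccc(O[Si](C(C)C)(C(C)C)C(C)C)c(C[C@H]3OC3(C)C)c1)O2 | intermediate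
16 | (2S)-2-{3-[((2R)-3,3-dimethyloxiran-2-yl)methyl]-4-(triisopropylsilyloxy)phenyl}-5,7-dihydroxy-6-(3-methylbut-2-enyl)chroman-4-one | CC(C)=CCc1c(O)cc2c(c1O)C(=O)C[C@@H](c1ccc(O[Si](C(C)C)(C(C)C)C(C)C)c(C[C@H]3OC3(C)C)c1)O2 | intermediate
17 | (2S)-2-{3-[((2R)-3,3-dimethyloxiran-2-yl)methyl]-4-hydroxyphenyl}-5,7-dihydroxy-6-(3-methylbut-2-enyl)chroman-4-one (CNP0158151.1) | CC(C)=CCc1c(O)cc2c(c1O)C(=O)C[C@@H](c1ccc(O)c(C[C@H]3OC3(C)C)c1)O2 | target

## Step count and risks

Total steps: 13. Longest linear sequence: 11 (from 2 through steps 3 to 13); the naringenin branch is 10 steps.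

Steps most likely to fail:

Step 2 (ring-B iodination). Ring A (C6/C8) may be iodinated as well, or ring B may take two iodines. The fallback sets out from 3 and comes back at 8. It replaces phenolate reactivity by hydrogen-bond-directed delivery of bromine: NBS with catalytic iPr2NH in CH2Cl2 at 0 °C brominates ortho to the free 4'-OH (the chelated 5-OH cannot engage) and gives (2S)-2-(3-bromo-4-hydroxyphenyl)-5-hydroxy-4-oxochroman-7-yl pivalate F1. F1 then takes the place of 4 in the nickel coupling with 7 and returns to the route at 8.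

Step 6 (nickel reductive coupling). The ortho-hydroxyaryl iodide may be protodeiodinated, and Zn may reduce the iodohydrin to an alkene. The fallback sets out from 4 and 6 and comes back at 8. Triol 6 is converted with CBr4/PPh3 into (2R)-1-bromo-3-methylbutane-2,3-diol F2. F2 is joined to 4 by light-driven silyl-radical cross-electrophile coupling: [Ir(dF(CF3)ppy)2(dtbbpy)]PF6, NiCl2·glyme, 4,4'-di-tert-butyl-2,2'-bipyridine, (Me3Si)3SiH, Na2CO3, DME, blue LEDs, rt. Here the alkyl radical is made by halogen abstraction and no metal reductant is present.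

Step 13 (final unveiling). The freed 4'-phenol can open the adjacent oxirane to a dihydrobenzofuran, and the silyl ether may not survive step 12 cleanly. The fallback sets out from 14 and comes back at 17, and changes the last protecting group and the way it is removed.
- Desilylation of 14 at the mesylate stage (TBAF/AcOH, THF, 0 °C) gives the phenol mesylate F3.
- Neutral O-allylation (allyl methyl carbonate, catalytic Pd(PPh3)4, THF) gives the 4'-O-allyl ether mesylate F4.
- K2CO3/MeOH closes the oxirane and removes the pivalate, through the pivaloyl allyl-ether epoxide F5 to the 7-hydroxy allyl-ether epoxide F6; the allyl ether is inert to carbonate.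
- The phenol is released last by zerovalent-palladium allyl transfer to morpholine (catalytic Pd(PPh3)4, morpholine, THF, rt), neutral and fluoride-free, giving 17.

## Further compounds

F1 | step 2 | (2S)-2-(3-bromo-4-hydroxyphenyl)-5-hydroxy-4-oxochroman-7-yl pivalate | CC(C)(C)C(=O)Oc1cc2c(c(O)c1)C(=O)C[C@@H](c1ccc(O)c(Br)c1)O2
F2 | step 6 | (2R)-1-bromo-3-methylbutane-2,3-diol | CC(C)(O)[C@@H](O)CBr
F3 | step 13 | (2S)-5-hydroxy-2-{4-hydroxy-3-[(2S)-3-hydroxy-3-methyl-2-(methylsulfonyloxy)butyl]phenyl}-6-(3-methylbut-2-enyl)-4-oxochroman-7-yl pivalate | CC(C)=CCc1c(OC(=O)C(C)(C)C)cc2c(c1O)C(=O)C[C@@H](c1ccc(O)c(C[C@H](OS(C)(=O)=O)C(C)(C)O)c1)O2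
F4 | step 13 | (2S)-2-{4-(allyloxy)-3-[(2S)-3-hydroxy-3-methyl-2-(methylsulfonyloxy)butyl]phenyl}-5-hydroxy-6-(3-methylbut-2-enyl)-4-oxochroman-7-yl pivalate | CC(C)=CCc1c(OC(=O)C(C)(C)C)cc2c(c1O)C(=O)C[C@@H](c1ccc(OCC=C)c(C[C@H](OS(C)(=O)=O)C(C)(C)O)c1)O2
F5 | step 13 | (2S)-2-{4-(allyloxy)-3-[((2R)-3,3-dimethyloxiran-2-yl)methyl]phenyl}-5-hydroxy-6-(3-methylbut-2-enyl)-4-oxochroman-7-yl pivalate | CC(C)=CCc1c(OC(=O)C(C)(C)C)cc2c(c1O)C(=O)C[C@@H](c1ccc(OCC=C)c(C[C@H]3OC3(C)C)c1)O2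
F6 | step 13 | (2S)-2-{4-(allyloxy)-3-[((2R)-3,3-dimethyloxiran-2-yl)methyl]phenyl}-5,7-dihydroxy-6-(3-methylbut-2-enyl)chroman-4-one | CC(C)=CCc1c(O)cc2c(c1O)C(=O)C[C@@H](c1ccc(OCC=C)c(C[C@H]3OC3(C)C)c1)O2
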